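The target is cut at the ynone C(=O)–C(sp) bond into a (3S)-chromane-2,4-dione thioester and a C14 diynol. In the diynol the carbinol carbon sits between the Z C=C and the first C≡C, which maps onto C2 of glyceraldehyde. The key Wittig step joins an octylidene ylide to the CHO carbon of (R)-glyceraldehyde acetonide and thereby makes the Z C=C beside the purchased O-bearing stereocentre in one operation; the dioxolane CH2O carbon later becomes the alkyne. The precursor is the five-membered dioxolane aldehyde; the benzo and pyrandione rings of the target take no part. The quaternary C3 is set by a catalytic Michael addition.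

Key step: step 2

Remark: the facial sense of the catalyst in step 12 cannot be fixed in advance; the quinidine-derived thiourea is written, its quinine-derived pseudo-enantiomer serves if the other face is attacked, and the configuration of 22 is to be proven before step 13.

Step 1
Reactants: 1 1,2:5,6-di-O-isopropylidene-D-mannitol (one molecule gives two of 2)
Product: 2 (R)-2,2-dimethyl-1,3-dioxolane-4-carbaldehyde
Conditions: NaIO4, sat. aq. NaHCO3, CH2Cl2, 0 °C → rt; used at once
Reagents that add atoms: none
Why: Periodate (Malaprade) cleavage of the central vicinal diol leaves the dioxolane stereocentre untouched, and fresh preparation avoids the oligomerised and partly epimerised material that the stored aldehyde tends to contain.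

Step 2
Reactants: 3 octyltriphenylphosphonium bromide; 2 (R)-2,2-dimethyl-1,3-dioxolane-4-carbaldehyde
Product: 5 (S)-2,2-dimethyl-4-[(Z)-non-1-en-1-yl]-1,3-dioxolane, via octylidenetriphenylphosphorane 4 (not isolated)
Conditions: NaN(SiMe3)2 (slightly less than 1 equiv relative to 3), THF, 0 °C; then 2, −78 °C → rt
Reagents that add atoms: none
Why: The salt-free unstabilised ylide 4 and the aldehyde carbon of 2 combine in a kinetically controlled [2+2] addition whose bent, reactant-like transition state places the heptyl chain and the dioxolane on the same side of the forming P–C–C–O ring, and stereospecific syn-loss of Ph3P=O from this cis ring then delivers the Z C=C. The closest known reaction type is the Z-selective Wittig olefination of 2,3-O-isopropylideneglyceraldehyde with unstabilised alkylidenephosphoranes. No ring of the target is closed and no stereocentre is made; the dioxolane C4 centre is a spectator, and its label switches from R to S purely through the CIP ranking (the alkenyl group ranks below CH2O, the formyl group above it). The selectivity needed is Z over E, secured by the sodium counter-ion, the absence of lithium salts, the low temperature and the α-branched aldehyde. Epimerisation at the α-alkoxy carbon is avoided because no free amide base is left and the aldehyde is consumed by the ylide at −78 °C faster than it can enolise.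

Step 3
Reactants: 5 (S)-2,2-dimethyl-4-[(Z)-non-1-en-1-yl]-1,3-dioxolane
Product: 6 (2S,3Z)-undec-3-ene-1,2-diol
Conditions: AcOH/H2O (4:1), 40 °C
Reagents that add atoms: none
Why: Mild aqueous acid hydrolysis of a terminal isopropylidene acetal should free both hydroxyls without ionising the allylic C–O bond, so the Z alkene and the stereocentre are kept.

Step 4
Reactants: 6 (2S,3Z)-undec-3-ene-1,2-diol
Product: 7 (2S,3Z)-1,2-bis[(triethylsilyl)oxy]undec-3-ene
Conditions: Et3SiCl, imidazole, DMF, 0 °C → rt
Reagents that add atoms: chlorotriethylsilane, CC[Si](Cl)(CC)CC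
Why: Imidazole-promoted silylation covers both hydroxyls, and the triethylsilyl group is chosen because its primary ether can be oxidised directly in step 5 while its secondary ether falls off with fluoride in step 8.

Step 5
Reactants: 7 (2S,3Z)-1,2-bis[(triethylsilyl)oxy]undec-3-ene
Product: 9 (2S,3Z)-2-[(triethylsilyl)oxy]undec-3-enal, via alkoxydimethylsulfonium chloride 8 (not isolated)
Conditions: (COCl)2, DMSO, CH2Cl2, −78 °C; 7, −78 → −40 °C; then Et3N, −78 → 0 °C; used crude
Reagents that add atoms: none
Why: Under Swern conditions the chlorodimethylsulfonium salt cleaves only the unhindered primary Si–O bond and turns it into the alkoxysulfonium salt 8, which the base converts into the aldehyde, while the secondary silyl ether is inert and the cold, brief contact with Et3N limits α-epimerisation.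

Step 6
Reactants: 9 (2S,3Z)-2-[(triethylsilyl)oxy]undec-3-enal
Product: 10 triethyl{[(3S,4Z)-dodec-4-en-1-yn-3-yl]oxy}silane
Conditions: dimethyl (1-diazo-2-oxopropyl)phosphonate, K2CO3, MeOH, 0 °C → rt
Reagents that add atoms: dimethyl (1-diazo-2-oxopropyl)phosphonate, COP(=O)(OC)C(=[N+]=[N-])C(C)=O
Why: In the Ohira–Bestmann (Seyferth–Gilbert) homologation the diazomethylphosphonate anion adds to the aldehyde, and phosphate and N2 loss with a 1,2-hydrogen shift give the terminal alkyne; the carbinol C–O bond is not touched, so the configuration is carried over.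

Step 7
Reactants: 10 triethyl{[(3S,4Z)-dodec-4-en-1-yn-3-yl]oxy}silane; 11 (bromoethynyl)triisopropylsilane
Product: 12 triethyl{[(5S,6Z)-1-(triisopropylsilyl)tetradeca-6-ene-1,3-diyn-5-yl]oxy}silane
Conditions: CuCl (cat.), NH2OH·HCl, 30% aq. n-BuNH2, Et2O, 0 °C
Reagents that add atoms: none
Why: In the Cadiot–Chodkiewicz coupling the copper acetylide of 10 joins the bromoalkyne to the unsymmetrical diyne, the bulky silyl group suppresses homocoupling, and hydroxylamine keeps the copper monovalent.

Step 8
Reactants: 12 triethyl{[(5S,6Z)-1-(triisopropylsilyl)tetradeca-6-ene-1,3-diyn-5-yl]oxy}silane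
Product: 13 (5S,6Z)-tetradeca-6-ene-1,3-diyn-5-ol
Conditions: Bu4NF, THF, 0 °C; kept cold in solution and used at once
Reagents that add atoms: none
Why: Fluoride should cleave the C(sp)–Si and the O–Si bond in one operation, so that no protecting group has to be removed after the sensitive ynone is in place.

Step 9
Reactants: 14 (2E,6E)-farnesol
Product: 15 methyl (2E,6E)-3,7,11-trimethyldodeca-2,6,10-trien-1-yl carbonate
Conditions: ClCO2Me, pyridine, CH2Cl2, 0 °C
Reagents that add atoms: methyl chloroformate, COC(=O)Cl
Why: Acylation of the primary allylic alcohol under basic conditions gives the allyl carbonate without allylic transposition or attack on the trisubstituted alkenes.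

Step 10
Reactants: 16 4-hydroxycoumarin (in excess); 15 methyl (2E,6E)-3,7,11-trimethyldodeca-2,6,10-trien-1-yl carbonate
Product: 17 4-hydroxy-3-[(2E,6E)-3,7,11-trimethyldodeca-2,6,10-trien-1-yl]-2H-chromen-2-one
Conditions: Pd(PPh3)4 (cat.), THF, rt
Reagents that add atoms: none
Why: In this Tsuji–Trost allylation zerovalent palladium ionises the carbonate, the methoxide set free deprotonates 16, and the soft enolate attacks the unsubstituted terminus of the π-allyl complex to give the linear 2E product at C3; any O-allyl isomer is re-ionised and funnelled to carbon, and the excess of 16 limits double allylation.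

Step 11
Reactants: 18 3-bromopropanoyl chloride; 19 ethanethiol
Product: 21 S-ethyl prop-2-enethioate, via S-ethyl 3-bromopropanethioate 20 (not isolated)
Conditions: Et3N (1 equiv), CH2Cl2, −20 °C; then Et3N (1.2 equiv), 0 °C → rt
Reagents that add atoms: none
Why: S-acylation of the thiol is followed by E1cB loss of HBr on addition of the second portion of base, and because all thiol is consumed before the acrylate appears, thia-Michael addition is avoided.

Step 12
Reactants: 17 4-hydroxy-3-[(2E,6E)-3,7,11-trimethyldodeca-2,6,10-trien-1-yl]-2H-chromen-2-one; 21 S-ethyl prop-2-enethioate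
Product: 22 S-ethyl 3-{(3S)-2,4-dioxo-3-[(2E,6E)-3,7,11-trimethyldodeca-2,6,10-trien-1-yl]-3,4-dihydro-2H-chromen-3-yl}propanethioate
Conditions: N-[3,5-bis(trifluoromethyl)phenyl]-N'-[(9R)-6'-methoxycinchonan-9-yl]thiourea (10 mol%, the thiourea of 9-amino-9-deoxy-epi-quinidine), toluene, 0 °C
Reagents that add atoms: none
Why: Proposed new method: the quinuclidine nitrogen of the catalyst deprotonates the acidic C4–OH of 17 to a tight ammonium enolate pair while the thiourea N–H bonds bind the thioester carbonyl of 21, so that C3 attacks the β-carbon inside a chiral ternary complex; the two flanks of C3 differ strongly (ring oxygen O1 on the C2 side, the fused benzo ring with its peri C5–H on the C4 side), which should give the ion pair one preferred orientation and expose one face of C3 to set the quaternary centre; the closest known reaction types are the cinchona-thiourea-catalysed Michael addition of cyclic β-keto esters to acrylic thioesters, which forms all-carbon quaternary centres, and the bifunctional-thiourea-catalysed dearomatising Michael addition of 1-substituted 2-naphthols.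

Step 13
Reactants: 22 S-ethyl 3-{(3S)-2,4-dioxo-3-[(2E,6E)-3,7,11-trimethyldodeca-2,6,10-trien-1-yl]-3,4-dihydro-2H-chromen-3-yl}propanethioate; 13 (5S,6Z)-tetradeca-6-ene-1,3-diyn-5-ol
Product: 23 (3S)-3-[(8S,9Z)-8-hydroxy-3-oxoheptadec-9-ene-4,6-diyn-1-yl]-3-[(2E,6E)-3,7,11-trimethyldodeca-2,6,10-trien-1-yl]-2H-chromene-2,4(3H)-dione
Conditions: PdCl2(dppf) (10 mol%; dppf = 1,1'-bis(diphenylphosphino)ferrocene), P(2-furyl)3 (25 mol%), CuI (1.7 equiv), Et3N, DMF, 50 °C, degassed
Reagents that add atoms: none
Why: In this thioester variant of the acyl Sonogashira coupling zerovalent palladium inserts into the C(O)–S bond, CuI with Et3N supplies the copper acetylide of the terminal diyne and binds the thiolate as CuSEt, and reductive elimination gives the ynone without nucleophilic base, so the lactone ring, the C3 centre, the Z alkene and the free carbinol should pass unchanged.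

Compound list
1 | 1,2:5,6-di-O-isopropylidene-D-mannitol, (1S,2S)-1,2-bis[(4R)-2,2-dimethyl-1,3-dioxolan-4-yl]ethane-1,2-diol | O[C@H]([C@H]1COC(C)(C)O1)[C@H](O)[C@H]1COC(C)(C)O1 | starting material
2 | (R)-2,2-dimethyl-1,3-dioxolane-4-carbaldehyde | O=C[C@H]1COC(C)(C)O1 | intermediate
3 | octyltriphenylphosphonium bromide | CCCCCCCC[P+](c1ccccc1)(c1ccccc1)c1ccccc1.[Br-] | starting material
4 | octylidenetriphenylphosphorane | CCCCCCCC=P(c1ccccc1)(c1ccccc1)c1ccccc1 | intermediate (not isolated)
5 | (S)-2,2-dimethyl-4-[(Z)-non-1-en-1-yl]-1,3-dioxolane | CCCCCCC/C=C\[C@H]1COC(C)(C)O1 | intermediate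
6 | (2S,3Z)-undec-3-ene-1,2-diol | CCCCCCC/C=C\[C@H](O)CO | intermediate
7 | (2S,3Z)-1,2-bis[(triethylsilyl)oxy]undec-3-ene | CCCCCCC/C=C\[C@H](O[Si](CC)(CC)CC)CO[Si](CC)(CC)CC | intermediate
8 | dimethyl{[(2S,3Z)-2-[(triethylsilyl)oxy]undec-3-en-1-yl]oxy}sulfonium chloride | CCCCCCC/C=C\[C@H](O[Si](CC)(CC)CC)CO[S+](C)C.[Cl-] | intermediate (not isolated)
9 | (2S,3Z)-2-[(triethylsilyl)oxy]undec-3-enal | CCCCCCC/C=C\[C@H](O[Si](CC)(CC)CC)C=O | intermediate
10 | triethyl{[(3S,4Z)-dodec-4-en-1-yn-3-yl]oxy}silane | CCCCCCC/C=C\[C@H](O[Si](CC)(CC)CC)C#C | intermediate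
11 | (bromoethynyl)triisopropylsilane | CC(C)[Si](C#CBr)(C(C)C)C(C)C | starting material
12 | triethyl{[(5S,6Z)-1-(triisopropylsilyl)tetradeca-6-ene-1,3-diyn-5-yl]oxy}silane | CCCCCCC/C=C\[C@H](O[Si](CC)(CC)CC)C#CC#C[Si](C(C)C)(C(C)C)C(C)C | intermediate
13 | (5S,6Z)-tetradeca-6-ene-1,3-diyn-5-ol | CCCCCCC/C=C\[C@H](O)C#CC#C | intermediate
14 | (2E,6E)-farnesol | OC/C=C(\C)CC/C=C(\C)CCC=C(C)C | starting material
15 | methyl (2E,6E)-3,7,11-trimethyldodeca-2,6,10-trien-1-yl carbonate | COC(=O)OC/C=C(\C)CC/C=C(\C)CCC=C(C)C | intermediate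
16 | 4-hydroxycoumarin | O=c1cc(O)c2ccccc2o1 | starting material
17 | 4-hydroxy-3-[(2E,6E)-3,7,11-trimethyldodeca-2,6,10-trien-1-yl]-2H-chromen-2-one | O=c1oc2ccccc2c(O)c1C/C=C(\C)CC/C=C(\C)CCC=C(C)C | intermediate
18 | 3-bromopropanoyl chloride | O=C(Cl)CCBr | starting material
19 | ethanethiol | CCS | starting material
20 | S-ethyl 3-bromopropanethioate | CCSC(=O)CCBr | intermediate (not isolated)
21 | S-ethyl prop-2-enethioate | CCSC(=O)C=C | intermediate
22 | S-ethyl 3-{(3S)-2,4-dioxo-3-[(2E,6E)-3,7,11-trimethyldodeca-2,6,10-trien-1-yl]-3,4-dihydro-2H-chromen-3-yl}propanethioate | CCSC(=O)CC[C@@]1(C/C=C(\C)CC/C=C(\C)CCC=C(C)C)C(=O)Oc2ccccc2C1=O | intermediate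
23 | (3S)-3-[(8S,9Z)-8-hydroxy-3-oxoheptadec-9-ene-4,6-diyn-1-yl]-3-[(2E,6E)-3,7,11-trimethyldodeca-2,6,10-trien-1-yl]-2H-chromene-2,4(3H)-dione | CCCCCCC/C=C\[C@H](O)C#CC#CC(=O)CC[C@@]1(C/C=C(\C)CC/C=C(\C)CCC=C(C)C)C(=O)Oc2ccccc2C1=O | target

Total step count: 13. Longest linear sequence: 9 steps (steps 1 to 8, then step 13); the chromanedione branch (steps 9 to 12) joins at step 13.

Steps most likely to fail

1. Step 12 (labelled step). The process at risk is weak or wrong-sense facial discrimination of the flat coumarin enolate, together with slow addition of this stabilised enolate to the thioacrylate. The fallback uses known chemistry, sets out from 17 and 21 and returns at 22. An Et3N-catalysed Michael addition in CH2Cl2 at rt, a reaction type established for 3-substituted 4-hydroxycoumarins and acrylic acceptors, should give racemic S-ethyl 3-{2,4-dioxo-3-[(2E,6E)-3,7,11-trimethyldodeca-2,6,10-trien-1-yl]-3,4-dihydro-2H-chromen-3-yl}propanethioate F1. Its enantiomers are separated by preparative HPLC on an amylose tris(3,5-dimethylphenylcarbamate) phase (hexane/i-PrOH), and the (3S) fraction is carried on as 22.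

2. Step 13. The processes at risk are oxidative homocoupling or decay of the terminal diynol before cross-coupling, conjugate addition of thiolate or amine to the new ynone, and slow activation of the C(O)–S bond. The fallback sets out from 22 and 13 and returns at 23.
   - Silver-assisted hydrolysis of the thioester (AgO2CCF3, wet THF) should give 3-{(3S)-2,4-dioxo-3-[(2E,6E)-3,7,11-trimethyldodeca-2,6,10-trien-1-yl]-3,4-dihydro-2H-chromen-3-yl}propanoic acid F2.
   - 13 is re-silylated (Et3SiCl, imidazole) to triethyl{[(5S,6Z)-tetradeca-6-ene-1,3-diyn-5-yl]oxy}silane F3.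
   - F2 is converted under neutral conditions with 1-chloro-N,N,2-trimethylprop-1-en-1-amine into the corresponding propanoyl chloride F4.
   - F4 is joined to F3 in a classical acyl Sonogashira coupling (PdCl2(PPh3)2, CuI, Et3N, THF, rt) to give (3S)-3-[(8S,9Z)-3-oxo-8-[(triethylsilyl)oxy]heptadec-9-ene-4,6-diyn-1-yl]-3-[(2E,6E)-3,7,11-trimethyldodeca-2,6,10-trien-1-yl]-2H-chromene-2,4(3H)-dione F5.
   - HF·pyridine with extra pyridine in THF at 0 °C then frees the carbinol to give 23.

3. Step 6. The process at risk is base-induced epimerisation of the α-silyloxy β,γ-unsaturated aldehyde, or migration of its double bond into conjugation, before the aldehyde is trapped. The fallback sets out from 9 and returns at 10. Dibromo-olefination without base (CBr4, PPh3, Zn, CH2Cl2, 0 °C; Corey–Fuchs) should give triethyl{[(3S,4Z)-1,1-dibromododeca-1,4-dien-3-yl]oxy}silane F6. Treatment with n-BuLi (2.1 equiv) in THF at −78 °C and a proton quench then gives 10.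

Further compounds
F1 | step 12 | racemic S-ethyl 3-{2,4-dioxo-3-[(2E,6E)-3,7,11-trimethyldodeca-2,6,10-trien-1-yl]-3,4-dihydro-2H-chromen-3-yl}propanethioate | CCSC(=O)CCC1(C/C=C(\C)CC/C=C(\C)CCC=C(C)C)C(=O)Oc2ccccc2C1=O
F2 | step 13 | 3-{(3S)-2,4-dioxo-3-[(2E,6E)-3,7,11-trimethyldodeca-2,6,10-trien-1-yl]-3,4-dihydro-2H-chromen-3-yl}propanoic acid | OC(=O)CC[C@@]1(C/C=C(\C)CC/C=C(\C)CCC=C(C)C)C(=O)Oc2ccccc2C1=O
F3 | step 13 | triethyl{[(5S,6Z)-tetradeca-6-ene-1,3-diyn-5-yl]oxy}silane | CCCCCCC/C=C\[C@H](O[Si](CC)(CC)CC)C#CC#C
F4 | step 13 | 3-{(3S)-2,4-dioxo-3-[(2E,6E)-3,7,11-trimethyldodeca-2,6,10-trien-1-yl]-3,4-dihydro-2H-chromen-3-yl}propanoyl chloride | ClC(=O)CC[C@@]1(C/C=C(\C)CC/C=C(\C)CCC=C(C)C)C(=O)Oc2ccccc2C1=O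
F5 | step 13 | (3S)-3-[(8S,9Z)-3-oxo-8-[(triethylsilyl)oxy]heptadec-9-ene-4,6-diyn-1-yl]-3-[(2E,6E)-3,7,11-trimethyldodeca-2,6,10-trien-1-yl]-2H-chromene-2,4(3H)-dione | CCCCCCC/C=C\[C@H](O[Si](CC)(CC)CC)C#CC#CC(=O)CC[C@@]1(C/C=C(\C)CC/C=C(\C)CCC=C(C)C)C(=O)Oc2ccccc2C1=O
F6 | step 6 | triethyl{[(3S,4Z)-1,1-dibromododeca-1,4-dien-3-yl]oxy}silane | CCCCCCC/C=C\[C@H](O[Si](CC)(CC)CC)C=C(Br)Br
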